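**Retrosynthetic overview**
1. Final events: the O9 silyl group is removed and O8 is methacryloylated on the finished bicycle; the ten-membered carbocycle (C1–C10) is closed last, by ring-closing metathesis across C1=C10 between a terminal vinyl group and the C10 acrylate.
2. The lactone ring (O6, C6, C7, C11, C12) is closed before it through the C7–C11 bond: a phosphine-triggered cycloisomerisation in which the α-carbon of an O6-bound acrylate opens a trans C7–C8 epoxide. This sets C7, frees the C8 hydroxyl and delivers the C11=C13 methylene at its final oxidation level.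
3. Enabling feature: the α-methylene-γ-butyrolactone is an acrylate ester of O6 whose α-carbon C11 lies 1,5 to C7, and the C7–C11 bond is anti to C8–O across C7–C8. This is the pattern left by rear-side opening of a trans epoxide flanked by the C6 and C9 carbinols.
4. The open-chain substrate comes from a C5–C6 Nozaki–Hiyama–Kishi union of an E iodo-diene (C1–C5, C15) with an epoxy aldehyde (C6–C10, C14). The epoxide is set by Sharpless epoxidation and C9 by an asymmetric Morita–Baylis–Hillman reaction.
5. Order of ring formation: epoxide (temporary), then lactone, then ten-membered ring.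

Key step: step 10

Remark: locants C1–C15 are germacranolide locants (C6/C7 lactone fusion, C8 acyloxy, C9 hydroxyl, C10 ester-bearing alkene carbon, C11 lactone α-carbon, C12 lactone carbonyl, C13 exocyclic methylene, C14 ester carbon, C15 methyl). Compounds 1, 4 and 5 are taken as purchasable.

**Step 1**
Reactants: 1 hex-1-en-5-yne
Product: 3 (1E)-1-iodo-2-methylhexa-1,5-diene, via alkenyldimethylalane 2 (not isolated)
Conditions: AlMe3 (2 equiv), Cp2ZrCl2 (0.25 equiv), CH2Cl2, 0 °C to rt; then I2, THF, −30 °C
Reagents that add atoms: trimethylaluminium (C[Al](C)C); iodine ([I][I])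
Why: Negishi zirconium-catalysed carboalumination adds methyl and aluminium syn across the terminal alkyne (methyl to the internal carbon) much faster than across the alkene, and iodinolysis with retention should give the E iodide.

**Step 2**
Reactants: 4 (2E)-4,4-dimethoxybut-2-enal; 5 1,1,1,3,3,3-hexafluoropropan-2-yl prop-2-enoate
Product: 7 methyl (3R,4E)-3-hydroxy-6,6-dimethoxy-2-methylidenehex-4-enoate, via hexafluoroisopropyl ester 6 (not isolated)
Conditions: β-isocupreidine (10 mol%), DMF, −55 °C; then MeOH, Et3N, 0 °C to rt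
Reagents that add atoms: methanol (CO)
Why: asymmetric Morita–Baylis–Hillman reaction in which the bifunctional cinchona amine–phenol catalyst should deliver the R carbinol (C9) from the activated acrylate, followed by transesterification of the activated ester with methanol.

**Step 3**
Reactants: 7 methyl (3R,4E)-3-hydroxy-6,6-dimethoxy-2-methylidenehex-4-enoate
Product: 8 methyl (3R,4E)-3-[(tert-butyldimethylsilyl)oxy]-6,6-dimethoxy-2-methylidenehex-4-enoate
Conditions: TBSCl, imidazole, DMF, rt
Reagents that add atoms: tert-butyldimethylsilyl chloride (CC(C)(C)[Si](C)(C)Cl)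
Why: standard silyl ether formation protects O9 with a group that is a poor leaving group toward phosphines and survives every step up to the last.

**Step 4**
Reactants: 8 methyl (3R,4E)-3-[(tert-butyldimethylsilyl)oxy]-6,6-dimethoxy-2-methylidenehex-4-enoate
Product: 9 methyl (3R,4E)-3-[(tert-butyldimethylsilyl)oxy]-2-methylidene-6-oxohex-4-enoate
Conditions: oxalic acid (cat.), THF–H2O 4:1, 0 °C to rt
Reagents that add atoms: water (O)
Why: mild acid hydrolysis of the dimethyl acetal of an enal is fast under conditions that leave the secondary silyl ether and the C9 stereocentre untouched.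

**Step 5**
Reactants: 9 methyl (3R,4E)-3-[(tert-butyldimethylsilyl)oxy]-2-methylidene-6-oxohex-4-enoate
Product: 10 methyl (3R,4E)-3-[(tert-butyldimethylsilyl)oxy]-6-hydroxy-2-methylidenehex-4-enoate
Conditions: NaBH4, CeCl3·7H2O, MeOH, −40 °C
Reagents that add atoms: none
Why: Luche reduction gives clean 1,2-reduction of the enal at low temperature without touching the methyl ester or the α-branched acrylate.

**Step 6**
Reactants: 10 methyl (3R,4E)-3-[(tert-butyldimethylsilyl)oxy]-6-hydroxy-2-methylidenehex-4-enoate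
Product: 11 methyl 2-{(S)-[(tert-butyldimethylsilyl)oxy][(2S,3R)-3-(hydroxymethyl)oxiran-2-yl]methyl}prop-2-enoate
Conditions: Ti(OiPr)4 (20 mol%), D-(−)-diethyl tartrate (24 mol%), t-BuOOH (anhydrous, in decane), 4 Å molecular sieves, CH2Cl2, −20 °C
Reagents that add atoms: tert-butyl hydroperoxide (CC(C)(C)OO)
Why: Katsuki–Sharpless asymmetric epoxidation of the primary E allylic alcohol sets C7 and C8 under reagent control (D-tartrate gives the 2R-type glycidol sense), while the electron-poor acrylate is not epoxidised.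

**Step 7**
Reactants: 11 methyl 2-{(S)-[(tert-butyldimethylsilyl)oxy][(2S,3R)-3-(hydroxymethyl)oxiran-2-yl]methyl}prop-2-enoate
Product: 12 methyl 2-{(S)-[(tert-butyldimethylsilyl)oxy][(2S,3S)-3-formyloxiran-2-yl]methyl}prop-2-enoate
Conditions: Dess–Martin periodinane, NaHCO3, CH2Cl2, 0 °C
Reagents that add atoms: none
Why: buffered Dess–Martin oxidation converts the epoxy alcohol into the epoxy aldehyde without epimerising C7 or opening the epoxide.

**Step 8**
Reactants: 12 methyl 2-{(S)-[(tert-butyldimethylsilyl)oxy][(2S,3S)-3-formyloxiran-2-yl]methyl}prop-2-enoate; 3 (1E)-1-iodo-2-methylhexa-1,5-diene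
Product: 13 methyl 2-[(S)-[(tert-butyldimethylsilyl)oxy]{(2S,3R)-3-[(1R,2E)-1-hydroxy-3-methylhepta-2,6-dien-1-yl]oxiran-2-yl}methyl]prop-2-enoate
Conditions: CrCl2 (4 equiv), NiCl2 (2 mol%), DMSO, rt
Reagents that add atoms: none
Why: Nozaki–Hiyama–Kishi coupling, in which the alkenylchromium species adds only to the aldehyde (ester, acrylate and epoxide tolerated) with retention of the E geometry, and Felkin–Anh addition (epoxide C–O bond anti to the incoming alkenyl group) should favour the erythro 6R carbinol.

**Step 9**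
Reactants: 13 methyl 2-[(S)-[(tert-butyldimethylsilyl)oxy]{(2S,3R)-3-[(1R,2E)-1-hydroxy-3-methylhepta-2,6-dien-1-yl]oxiran-2-yl}methyl]prop-2-enoate
Product: 14 (1R,2E)-1-{(2R,3S)-3-[(S)-[(tert-butyldimethylsilyl)oxy](3-methoxy-3-oxoprop-1-en-2-yl)methyl]oxiran-2-yl}-3-methylhepta-2,6-dien-1-yl prop-2-enoate
Conditions: acryloyl chloride, i-Pr2NEt, CH2Cl2, −20 to 0 °C
Reagents that add atoms: acryloyl chloride (C=CC(=O)Cl)
Why: O-acylation of the only free hydroxyl under cold, weakly basic conditions installs the latent C11–C13 unit on O6 without Payne rearrangement of the epoxy alcohol.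

**Step 10**
Reactants: 14 (1R,2E)-1-{(2R,3S)-3-[(S)-[(tert-butyldimethylsilyl)oxy](3-methoxy-3-oxoprop-1-en-2-yl)methyl]oxiran-2-yl}-3-methylhepta-2,6-dien-1-yl prop-2-enoate
Product: 17 methyl (3S,4S)-3-[(tert-butyldimethylsilyl)oxy]-4-hydroxy-2-methylidene-4-{(2R,3R)-2-[(1E)-2-methylhexa-1,5-dien-1-yl]-4-methylidene-5-oxooxolan-3-yl}butanoate, via phosphonium enolate 15 (not isolated), via phosphonium alkoxide 16 (not isolated)
Conditions: PMe3 (30 mol%), t-BuOH–THF 1:1, 0.01 M, 23 to 40 °C
Reagents that add atoms: none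
Why: Proposed new method: trimethylphosphine adds reversibly to the terminal carbon (C13) of the unsubstituted O6 acrylate to give the β-phosphonium ester enolate 15, whose α-carbon C11 opens the C7–C8 epoxide from the rear to give alkoxide 16; the C8 alkoxide then takes the C11 proton and trimethylphosphine leaves by E1cB elimination, which turns the catalyst over and unveils the C11=C13 methylene with no atom gained or lost. The closest known reaction type is the phosphine-mediated intramolecular Morita–Baylis–Hillman alkylation (enones with tethered epoxides or alkyl halides) together with the Rauhut–Currier cycloisomerisation; new are the acrylate ester as latent enolate and the lactone as the ring formed. The γ-butyrolactone (O6, C6, C7, C11, C12) is closed in the 5-exo-tet mode. C7 is set by stereospecific inversion at the epoxide carbon and C8 keeps its epoxide configuration, so the erythro trans-epoxy alcohol is translated into the trans 6,7-fusion and the anti C7–C11/C8–O array of the target. The step needs attack at C7 and not at C8 (6-endo), and phosphine addition to the O6 acrylate and not to the C10 acrylate: the three-atom tether and the silyloxy-bearing C9 next to C8 should secure the first, the α-branching of the C10 acrylate the second. High dilution and the protic medium (epoxide activation, fast protonation of the C8 alkoxide) should hold back intermolecular Rauhut–Currier dimerisation and migration of the lactone to O8.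

**Step 11**
Reactants: 17 methyl (3S,4S)-3-[(tert-butyldimethylsilyl)oxy]-4-hydroxy-2-methylidene-4-{(2R,3R)-2-[(1E)-2-methylhexa-1,5-dien-1-yl]-4-methylidene-5-oxooxolan-3-yl}butanoate
Product: 18 methyl (3aR,4S,5S,6E,10E,11aR)-5-[(tert-butyldimethylsilyl)oxy]-4-hydroxy-10-methyl-3-methylidene-2-oxo-2,3,3a,4,5,8,9,11a-octahydrocyclodeca[b]furan-6-carboxylate
Conditions: second-generation Grubbs catalyst (10 mol%), 1,4-benzoquinone (20 mol%), toluene, 1 mM, 80 °C
Reagents that add atoms: none
Why: ring-closing metathesis, in which the ruthenium alkylidene formed at the monosubstituted vinyl group should close onto the C10 acrylate to give the ring-cis trisubstituted enoate (E by the sequence rule), because closure onto the lactone methylene would need an eight-membered ring holding the E C4=C5 alkene.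

**Step 12**
Reactants: 18 methyl (3aR,4S,5S,6E,10E,11aR)-5-[(tert-butyldimethylsilyl)oxy]-4-hydroxy-10-methyl-3-methylidene-2-oxo-2,3,3a,4,5,8,9,11a-octahydrocyclodeca[b]furan-6-carboxylate
Product: 19 methyl (3aS,4S,5S,6E,10E,11aR)-5-[(tert-butyldimethylsilyl)oxy]-10-methyl-3-methylidene-4-[(2-methylprop-2-enoyl)oxy]-2-oxo-2,3,3a,4,5,8,9,11a-octahydrocyclodeca[b]furan-6-carboxylate
Conditions: methacrylic anhydride, Et3N, DMAP, CH2Cl2, 0 °C to rt
Reagents that add atoms: methacrylic anhydride (C=C(C)C(=O)OC(=O)C(C)=C)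
Why: DMAP-catalysed acylation of the single free hydroxyl (O8, freed in step 10) places the methacrylate regiospecifically while O9 is still silylated.

**Step 13**
Reactants: 19 methyl (3aS,4S,5S,6E,10E,11aR)-5-[(tert-butyldimethylsilyl)oxy]-10-methyl-3-methylidene-4-[(2-methylprop-2-enoyl)oxy]-2-oxo-2,3,3a,4,5,8,9,11a-octahydrocyclodeca[b]furan-6-carboxylate
Product: 20 methyl (3aS,4S,5S,6E,10E,11aR)-5-hydroxy-10-methyl-3-methylidene-4-[(2-methylprop-2-enoyl)oxy]-2-oxo-2,3,3a,4,5,8,9,11a-octahydrocyclodeca[b]furan-6-carboxylate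
Conditions: HF·pyridine, THF–pyridine, 0 °C to rt
Reagents that add atoms: none
Why: fluoride-mediated desilylation under buffered acidic conditions frees O9 without O8-to-O9 acyl migration or conjugate addition to the two Michael acceptors.

**Compound list**
1 | hex-1-en-5-yne | C=CCCC#C | starting material
2 | [(1E)-2-methylhexa-1,5-dien-1-yl]dimethylalane | C=CCC/C(C)=C/[Al](C)C | intermediate
3 | (1E)-1-iodo-2-methylhexa-1,5-diene | C=CCC/C(C)=C/I | intermediate
4 | (2E)-4,4-dimethoxybut-2-enal | COC(OC)/C=C/C=O | starting material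
5 | 1,1,1,3,3,3-hexafluoropropan-2-yl prop-2-enoate | C=CC(=O)OC(C(F)(F)F)C(F)(F)F | starting material
6 | 1,1,1,3,3,3-hexafluoropropan-2-yl (3R,4E)-3-hydroxy-6,6-dimethoxy-2-methylidenehex-4-enoate | COC(OC)/C=C/[C@@H](O)C(=C)C(=O)OC(C(F)(F)F)C(F)(F)F | intermediate
7 | methyl (3R,4E)-3-hydroxy-6,6-dimethoxy-2-methylidenehex-4-enoate | COC(OC)/C=C/[C@@H](O)C(=C)C(=O)OC | intermediate
8 | methyl (3R,4E)-3-[(tert-butyldimethylsilyl)oxy]-6,6-dimethoxy-2-methylidenehex-4-enoate | COC(OC)/C=C/[C@@H](O[Si](C)(C)C(C)(C)C)C(=C)C(=O)OC | intermediate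
9 | methyl (3R,4E)-3-[(tert-butyldimethylsilyl)oxy]-2-methylidene-6-oxohex-4-enoate | O=C/C=C/[C@@H](O[Si](C)(C)C(C)(C)C)C(=C)C(=O)OC | intermediate
10 | methyl (3R,4E)-3-[(tert-butyldimethylsilyl)oxy]-6-hydroxy-2-methylidenehex-4-enoate | OC/C=C/[C@@H](O[Si](C)(C)C(C)(C)C)C(=C)C(=O)OC | intermediate
11 | methyl 2-{(S)-[(tert-butyldimethylsilyl)oxy][(2S,3R)-3-(hydroxymethyl)oxiran-2-yl]methyl}prop-2-enoate | OC[C@H]1O[C@@H]1[C@@H](O[Si](C)(C)C(C)(C)C)C(=C)C(=O)OC | intermediate
12 | methyl 2-{(S)-[(tert-butyldimethylsilyl)oxy][(2S,3S)-3-formyloxiran-2-yl]methyl}prop-2-enoate | O=C[C@H]1O[C@@H]1[C@@H](O[Si](C)(C)C(C)(C)C)C(=C)C(=O)OC | intermediate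
13 | methyl 2-[(S)-[(tert-butyldimethylsilyl)oxy]{(2S,3R)-3-[(1R,2E)-1-hydroxy-3-methylhepta-2,6-dien-1-yl]oxiran-2-yl}methyl]prop-2-enoate | C=CCC/C(C)=C/[C@@H](O)[C@H]1O[C@@H]1[C@@H](O[Si](C)(C)C(C)(C)C)C(=C)C(=O)OC | intermediate
14 | (1R,2E)-1-{(2R,3S)-3-[(S)-[(tert-butyldimethylsilyl)oxy](3-methoxy-3-oxoprop-1-en-2-yl)methyl]oxiran-2-yl}-3-methylhepta-2,6-dien-1-yl prop-2-enoate | C=CCC/C(C)=C/[C@@H](OC(=O)C=C)[C@H]1O[C@@H]1[C@@H](O[Si](C)(C)C(C)(C)C)C(=C)C(=O)OC | intermediate
15 | phosphonium enolate (trimethylphosphine adduct of 14 at C13, zwitterion) | C=CCC/C(C)=C/[C@@H](OC([O-])=CC[P+](C)(C)C)[C@H]1O[C@@H]1[C@@H](O[Si](C)(C)C(C)(C)C)C(=C)C(=O)OC | intermediate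
16 | phosphonium alkoxide (cyclised lactone with C11 trimethylphosphoniomethyl group and C8 alkoxide, zwitterion, C11 undefined) | C=CCC/C(C)=C/[C@H]1OC(=O)C(C[P+](C)(C)C)[C@@H]1[C@H]([O-])[C@@H](O[Si](C)(C)C(C)(C)C)C(=C)C(=O)OC | intermediate
17 | methyl (3S,4S)-3-[(tert-butyldimethylsilyl)oxy]-4-hydroxy-2-methylidene-4-{(2R,3R)-2-[(1E)-2-methylhexa-1,5-dien-1-yl]-4-methylidene-5-oxooxolan-3-yl}butanoate | C=CCC/C(C)=C/[C@H]1OC(=O)C(=C)[C@@H]1[C@H](O)[C@@H](O[Si](C)(C)C(C)(C)C)C(=C)C(=O)OC | intermediate
18 | methyl (3aR,4S,5S,6E,10E,11aR)-5-[(tert-butyldimethylsilyl)oxy]-4-hydroxy-10-methyl-3-methylidene-2-oxo-2,3,3a,4,5,8,9,11a-octahydrocyclodeca[b]furan-6-carboxylate | O[C@H]1[C@H]2C(=C)C(=O)O[C@@H]2/C=C(\C)CC/C=C(/C(=O)OC)[C@@H]1O[Si](C)(C)C(C)(C)C | intermediate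
19 | methyl (3aS,4S,5S,6E,10E,11aR)-5-[(tert-butyldimethylsilyl)oxy]-10-methyl-3-methylidene-4-[(2-methylprop-2-enoyl)oxy]-2-oxo-2,3,3a,4,5,8,9,11a-octahydrocyclodeca[b]furan-6-carboxylate | C=C(C)C(=O)O[C@H]1[C@H]2C(=C)C(=O)O[C@@H]2/C=C(\C)CC/C=C(/C(=O)OC)[C@@H]1O[Si](C)(C)C(C)(C)C | intermediate
20 | methyl (3aS,4S,5S,6E,10E,11aR)-5-hydroxy-10-methyl-3-methylidene-4-[(2-methylprop-2-enoyl)oxy]-2-oxo-2,3,3a,4,5,8,9,11a-octahydrocyclodeca[b]furan-6-carboxylate | C=C(C)C(=O)O[C@H]1[C@H]2C(=C)C(=O)O[C@@H]2/C=C(\C)CC/C=C(/C(=O)OC)[C@@H]1O | target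

**Total step count:** 13
**Longest linear sequence:** 12 steps (steps 2 to 13, from 4)

**Steps most likely to fail**

1. Step 10 (proposed new method). The ester enolate may form in too low a concentration to open the epoxide, intermolecular Rauhut–Currier oligomerisation of the acrylate may win, or the lactone may migrate to O8 under the basic conditions. Fallback with known reaction types, setting out from 13: esterification with 2-(diethoxyphosphoryl)acetic acid (N,N'-dicyclohexylcarbodiimide, DMAP, CH2Cl2) would give the O6 diethylphosphonoacetate F1. Deprotonation (NaH, THF, 0 °C to rt) would let the stabilised carbanion open the epoxide at C7 in the same 5-exo mode with inversion, to give the α-phosphono lactone F2. Horner–Wadsworth–Emmons methylenation of its sodium salt with paraformaldehyde would give 17, where the route is rejoined.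

2. Step 11. The ruthenium alkylidene may fail to engage the hindered, electron-poor C10 acrylate in a ten-membered closure, so that cross-metathesis oligomers of the terminal alkene form instead. Fallback, setting out from 12 and 3: the C1=C10 bond is made first and the ring is closed at C5–C6. Cross-metathesis of the acrylate of 12 with the terminal alkene of 3 (second-generation Grubbs catalyst, CH2Cl2, 40 °C, excess 3) should give the E trisubstituted enoate, iodo epoxy aldehyde F3. Intramolecular Nozaki–Hiyama–Kishi reaction (CrCl2, NiCl2 cat., DMSO–THF, 2 mM) would close the ten-membered ring to the macrocyclic epoxy alcohol F4. Acryloylation as in step 9 would give the macrocyclic acrylate F5, and the transannular version of the step 10 cyclisation would return the route at 18.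

3. Step 8. Facial selectivity in the addition to the epoxy aldehyde may be poor (Felkin–Anh against chelate control by chromium), giving a C6 epimer mixture. Fallback, setting out from 13 as the epimer mixture: Dess–Martin oxidation would give the epoxy dienone F6, and chelation-controlled 1,2-reduction with Zn(BH4)2 (Et2O, −20 °C; zinc bridging the ketone and epoxide oxygens, hydride from the open face) would return erythro-13, where the route is rejoined.

**Further compounds**
F1 | step 10 | O6 2-(diethoxyphosphoryl)acetate of epoxy alcohol 13 | C=CCC/C(C)=C/[C@@H](OC(=O)CP(=O)(OCC)OCC)[C@H]1O[C@@H]1[C@@H](O[Si](C)(C)C(C)(C)C)C(=C)C(=O)OC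
F2 | step 10 | α-(diethoxyphosphoryl) lactone corresponding to 17 (C11 epimers, phosphonate in place of the methylene) | C=CCC/C(C)=C/[C@H]1OC(=O)C(P(=O)(OCC)OCC)[C@@H]1[C@H](O)[C@@H](O[Si](C)(C)C(C)(C)C)C(=C)C(=O)OC
F3 | step 11 | open-chain iodo epoxy aldehyde with the C1=C10 enoate in place (cross-metathesis product of 12 and 3) | O=C[C@H]1O[C@@H]1[C@@H](O[Si](C)(C)C(C)(C)C)/C(C(=O)OC)=C\CC/C(C)=C/I
F4 | step 11 | macrocyclic epoxy alcohol (ten-membered ring, C7–C8 epoxide, free 6R hydroxyl, O9 silyl ether) | O[C@@H]1/C=C(\C)CC/C=C(/C(=O)OC)[C@H](O[Si](C)(C)C(C)(C)C)[C@H]2O[C@H]12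
F5 | step 11 | O6 acrylate of macrocyclic epoxy alcohol F4 | C=CC(=O)O[C@@H]1/C=C(\C)CC/C=C(/C(=O)OC)[C@H](O[Si](C)(C)C(C)(C)C)[C@H]2O[C@H]12
F6 | step 8 | epoxy dienone (C6 ketone of 13) | C=CCC/C(C)=C/C(=O)[C@H]1O[C@@H]1[C@@H](O[Si](C)(C)C(C)(C)C)C(=C)C(=O)OC
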